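**Retrosynthetic overview**
- The route rests on arene carbon C1′: it lies between the oxygen-bearing carbons C2′ and C6′ and carries the crowded benzylic methine Cα (bonded to the isobutyl CH2 and to decalin C1). It is therefore brought in as an alkyne carbon, and the benzene ring is grown around it last.
- Arene: ynol silyl ether 36 + 3-ethoxycyclobutenone 37 → phenol 42 (bonds C1′–C2′, C5′–C6′, C2′–C3′), then diformylation at C3′/C5′, O-de-ethylation and desilylation.
- 36 ⇐ methyl ester 33 (ester → ynolate → O-silylation) ⇐ C1 acetic acid 24 by auxiliary-controlled methallylation (sets Cα) and hydrogenation.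
- 24 ⇐ dienone 10: cuprate addition at C1, reduction to the trans-decalin, carbonyl shift C3 → C4, methyl addition at C4.
- Ring order: ring B from (S)-carvone, ring A by chiral-imine Robinson annulation, benzene ring last.

Key step: step 21

Remark: the decalin is numbered as an eudesmane (C1–C10, C11 = carbinol carbon on C7); Cα is the benzylic methine and C1′–C6′ are the arene carbons. "ent-Eudesman-1-yl" means the core of the target: trans-decalin, C10 methyl and C7 substituent cis, C1 substituent axial and trans to the C10 methyl, 4-OH axial and cis to the C10 methyl. "15-nor" means without the C4 methyl.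
Remark: step 1 gives both C2 epimers of 2, and step 8 is assumed to give mainly the 3,4-trans isomer drawn for 16 and 17. Neither matters: C2 becomes trigonal in step 3, and C3/C4 lose their configuration in steps 9 and 10.

Step 1
Reactants: 1 (S)-(+)-carvone
Product: 2 (2S,5S)-dihydrocarvone (accompanied by its 2R epimer)
Conditions: LiBH(s-Bu)3, THF, −78 °C; NH4Cl (aq)
Reagents that add atoms: none
Why: Conjugate hydride reduction by the hindered borohydride (Selectride 1,4-reduction of an enone without a β-alkyl branch), followed by protonation on work-up, should leave C5 and the isopropenyl group untouched.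

Step 2
Reactants: 2 (2S,5S)-dihydrocarvone
Product: 3 (2S,5S)-5-(2-hydroxypropan-2-yl)-2-methylcyclohexan-1-one
Conditions: Co(acac)2 (cat.), PhSiH3, O2 (1 atm), THF, rt; Na2S2O3 (aq)
Reagents that add atoms: dioxygen, O=O
Why: Mukaiyama hydration (hydrogen-atom transfer to the 1,1-disubstituted alkene, O2 capture of the tertiary radical, reduction of the peroxide) should give the Markovnikov C11 carbinol in the presence of the ketone.

Step 3
Reactants: 3 hydroxy ketone; 4 (S)-1-phenylethylamine; 5 methyl vinyl ketone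
Product: 8 (2R,5S)-5-(2-hydroxypropan-2-yl)-2-methyl-2-(3-oxobutyl)cyclohexan-1-one, via imine 6 (not isolated), via Michael imine 7 (not isolated)
Conditions: 4, 4 Å MS, PhMe, 60 °C; then 5, THF, rt; then 10% AcOH (aq), rt
Reagents that add atoms: methyl vinyl ketone (5), CC(=O)C=C; water, O
Why: Asymmetric Michael addition of a chiral imine (d'Angelo reaction): the more substituted secondary enamine tautomer of 6 adds to the enone in an aza-ene-like transition state on the face fixed by the (S)-1-phenylethyl group, which should set quaternary C10 as R (methyl cis to the C7 substituent), and mild hydrolysis of 7 releases the amine.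

Step 4
Reactants: 8 diketone
Product: 9 (4aR,7S)-7-(2-hydroxypropan-2-yl)-4a-methyl-4,4a,5,6,7,8-hexahydronaphthalen-2(3H)-one (11-hydroxy-15-nor-ent-eudesm-4-en-3-one)
Conditions: NaOMe, MeOH, 60 °C
Reagents that add atoms: none
Why: Intramolecular aldol condensation (second stage of the Robinson annulation) closes ring A by attack of the methyl ketone enolate on the ring carbonyl and dehydrates to the conjugated enone without creating a stereocentre.

Step 5
Reactants: 9 enone
Product: 10 (4aR,7S)-7-(2-hydroxypropan-2-yl)-4a-methyl-5,6,7,8-tetrahydronaphthalen-2(4aH)-one (the 1,4-dien-3-one)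
Conditions: DDQ, dioxane, reflux
Reagents that add atoms: none
Why: DDQ dehydrogenation of a 3-oxo-4-ene under neutral conditions removes H1 and H2 through the cross-conjugated dienol, the usual entry to 1,4-dien-3-ones of angularly methylated octalones; the tertiary alcohol is inert.

Step 6
Reactants: 10 dienone; 11 (1,3-dioxolan-2-ylmethyl)magnesium bromide
Product: 13 (4R,4aR,7S)-4-(1,3-dioxolan-2-ylmethyl)-7-(2-hydroxypropan-2-yl)-4a-methyl-4,4a,5,6,7,8-hexahydronaphthalen-2(3H)-one (C1 chain trans to the C10 methyl), via bis-silyl dienol ether 12 (not isolated)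
Conditions: 11 (3.5 equiv), CuBr·SMe2 (20 mol %), Me3SiCl, THF, −40 → 0 °C; then K2CO3, MeOH, rt
Reagents that add atoms: (1,3-dioxolan-2-ylmethyl)magnesium bromide (11), Br[Mg]CC1OCCO1
Why: Copper-catalysed, Me3SiCl-accelerated conjugate addition should go to the less substituted β-carbon C1 of the cross-conjugated dienone by axial attack on the face opposite the C10 methyl (the known behaviour of angularly methylated 1,4-dien-3-ones), which sets C1 with the masked acetaldehyde chain trans to that methyl; methanolysis of 12 returns the 4-en-3-one.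

Step 7
Reactants: 13 enone acetal
Product: 15 1-(1,3-dioxolan-2-ylmethyl)-3,11-bis(triethylsilyloxy)-15-nor-ent-eudesm-3-ene (H5 trans to the C10 methyl), via dilithium enolate alkoxide 14 (not isolated)
Conditions: Li, NH3(l)/THF, −78 °C; isoprene; NH3 evaporated; then Et3SiCl, Et3N, THF, 0 °C
Reagents that add atoms: chlorotriethylsilane, CC[Si](Cl)(CC)CC
Why: Dissolving-metal (Birch-type) reduction of the 4-en-3-one protonates C5 axially to give the trans ring fusion (the axial C1 chain meets only this incoming proton) and leaves the C3–C4 enolate, which is trapped regiospecifically together with the C11 alkoxide (reductive silylation).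

Step 8
Reactants: 15 silyl enol ether
Product: 17 1-(1,3-dioxolan-2-ylmethyl)-3,11-bis(triethylsilyloxy)-15-nor-ent-eudesman-4-ol (3,4-trans), via alkylborane 16 (not isolated)
Conditions: BH3·THF, THF, 0 °C → rt; then 3 M NaOH, 30% H2O2, 0 °C
Reagents that add atoms: hydrogen peroxide, OO
Why: Hydroboration of a silyl enol ether places boron on C4, the carbon β to oxygen, by syn addition from the face away from the C10 methyl, and oxidation with retention should give the 4-hydroxy-3-silyloxy compound.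

Step 9
Reactants: 17 alcohol
Product: 18 1-(1,3-dioxolan-2-ylmethyl)-3,11-bis(triethylsilyloxy)-15-nor-ent-eudesman-4-one
Conditions: Dess–Martin periodinane, NaHCO3, CH2Cl2, rt
Reagents that add atoms: none
Why: Dess–Martin oxidation under bicarbonate buffer converts the secondary C4 alcohol into the ketone without epimerising C5 or cleaving the silyl ethers or the acetal.

Step 10
Reactants: 18 α-silyloxy ketone
Product: 19 1-(1,3-dioxolan-2-ylmethyl)-11-(triethylsilyloxy)-15-nor-ent-eudesman-4-one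
Conditions: SmI2, THF/MeOH, −78 °C
Reagents that add atoms: none
Why: SmI2 (divalent samarium) reduces the ketone to a ketyl that expels the α-silyloxy group (samarium diiodide deoxygenation of α-oxygenated ketones), and the C3–C4 enolate is protonated at C3 by methanol, which completes the carbonyl shift from C3 to C4 while C5 is never enolised.

Step 11
Reactants: 19 ketone
Product: 20 1-(1,3-dioxolan-2-ylmethyl)-11-(triethylsilyloxy)-ent-eudesman-4-ol (4-OH axial and cis to the C10 methyl)
Conditions: MeLi, CeCl3, THF, −78 °C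
Reagents that add atoms: methyllithium, [Li]C
Why: The weakly basic organocerium reagent adds to the enolisable ketone without deprotonating C5 (organocerium 1,2-addition), and attack along the equatorial trajectory, the axial one being blocked by the syn-axial C10 methyl, should set C4 with equatorial methyl and axial hydroxyl, the known outcome of methylmetal additions to 4-oxo-nor-eudesmanes.

Step 12
Reactants: 20 acetal
Product: 21 2-(4,11-dihydroxy-ent-eudesman-1-yl)acetaldehyde
Conditions: 1 M HCl, THF, rt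
Reagents that add atoms: water, O
Why: Acid hydrolysis of the dioxolane (acetal hydrolysis) unmasks the aldehyde and removes the C11 silyl ether at the same time; both tertiary alcohols tolerate dilute acid at room temperature.

Step 13
Reactants: 21 aldehyde
Product: 22 2-(4,11-dihydroxy-ent-eudesman-1-yl)acetic acid
Conditions: NaClO2, NaH2PO4, 2-methyl-2-butene, t-BuOH/H2O, rt
Reagents that add atoms: sodium chlorite, [Na+].[O-]Cl=O
Why: Pinnick oxidation converts the aldehyde into the acid under buffered conditions that leave the tertiary alcohols and all stereocentres untouched.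

Step 14
Reactants: 22 dihydroxy acid
Product: 24 2-[4,11-bis(triethylsilyloxy)-ent-eudesman-1-yl]acetic acid, via silyl ester 23 (not isolated)
Conditions: Et3SiOTf, 2,6-lutidine, CH2Cl2, 0 °C → rt; then K2CO3, MeOH/H2O, 0 °C
Reagents that add atoms: triethylsilyl trifluoromethanesulfonate, CC[Si](CC)(CC)OS(=O)(=O)C(F)(F)F
Why: The silyl triflate silylates both hindered tertiary alcohols and the acid (silyl ether protection), and mild carbonate hydrolysis cleaves only the labile silyl ester 23.

Step 15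
Reactants: 24 acid; 25 (S)-4-benzyl-2-oxazolidinone
Product: 27 (S)-4-benzyl-3-{2-[4,11-bis(triethylsilyloxy)-ent-eudesman-1-yl]acetyl}oxazolidin-2-one, via mixed pivalic anhydride 26 (not isolated)
Conditions: t-BuCOCl, Et3N, THF, −20 °C; then 25, LiCl, rt
Reagents that add atoms: (S)-4-benzyl-2-oxazolidinone (25), O=C1N[C@@H](Cc2ccccc2)CO1
Why: N-Acylation of the oxazolidinone through the mixed anhydride (Evans auxiliary attachment) takes place at the unhindered side-chain carbonyl and touches no stereocentre.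

Step 16
Reactants: 27 acyl oxazolidinone; 28 3-bromo-2-methylpropene
Product: 30 (S)-4-benzyl-3-{(2S)-2-[4,11-bis(triethylsilyloxy)-ent-eudesman-1-yl]-4-methylpent-4-enoyl}oxazolidin-2-one, via sodium enolate 29 (not isolated)
Conditions: NaN(SiMe3)2, THF, −78 °C; then 28, −78 → −40 °C
Reagents that add atoms: 3-bromo-2-methylpropene (28), CC(=C)CBr
Why: Evans asymmetric alkylation: the chelated Z-sodium enolate 29 is alkylated by the reactive allylic bromide on the face opposite the benzyl group of the (S)-auxiliary, which should set Cα as S, the same facial sense as in the allylation of simple (S)-4-benzyl-3-acyl oxazolidinones.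

Step 17
Reactants: 30 methallylated imide
Product: 31 (S)-4-benzyl-3-{(2S)-2-[4,11-bis(triethylsilyloxy)-ent-eudesman-1-yl]-4-methylpentanoyl}oxazolidin-2-one
Conditions: H2 (1 atm), Pd on carbon, EtOAc, rt
Reagents that add atoms: none
Why: Heterogeneous catalytic hydrogenation saturates the 1,1-disubstituted alkene to the isobutyl group; nothing else in 30 is reducible under these conditions and Cα is not affected.

Step 18
Reactants: 31 imide
Product: 32 (2S)-2-[4,11-bis(triethylsilyloxy)-ent-eudesman-1-yl]-4-methylpentanoic acid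
Conditions: LiOH, H2O2, THF/H2O, 0 °C; Na2SO3 (aq); cold 0.5 M HCl to pH 3
Reagents that add atoms: hydrogen peroxide, OO
Why: Lithium hydroperoxide attacks the exocyclic imide carbonyl even in α-branched substrates (Evans auxiliary cleavage) and sulfite reduces the peracid, so the acid is released without epimerisation of Cα.

Step 19
Reactants: 32 acid
Product: 33 methyl (2S)-2-[4,11-bis(triethylsilyloxy)-ent-eudesman-1-yl]-4-methylpentanoate
Conditions: MeI, K2CO3, DMF, rt
Reagents that add atoms: iodomethane, CI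
Why: O-Alkylation of the carboxylate (SN2 esterification) gives the methyl ester needed for ynolate formation under conditions that do not epimerise Cα.

Step 20
Reactants: 33 methyl ester
Product: 36 triisopropyl{[(3S)-3-[4,11-bis(triethylsilyloxy)-ent-eudesman-1-yl]-5-methylhex-1-yn-1-yl]oxy}silane (ynol silyl ether), via dibromo enolate 34 (not isolated), via lithium ynolate 35 (not isolated)
Conditions: CH2Br2, lithium 2,2,6,6-tetramethylpiperidide, THF, −78 °C; 33; then n-BuLi, −78 → 0 °C; then i-Pr3SiCl, −78 °C → rt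
Reagents that add atoms: dibromomethane, BrCBr; chlorotri(propan-2-yl)silane, CC(C)[Si](Cl)(C(C)C)C(C)C
Why: Kowalski homologation stopped at the ynolate: LiCHBr2 adds to the ester to give enolate 34, bromine–lithium exchange and 1,2-shift of Cα with retention give ynolate 35, and the bulky silyl chloride silylates it on oxygen, the established route to triisopropylsilyloxyalkynes.

Step 21
Reactants: 36 ynol silyl ether; 37 3-ethoxycyclobut-2-en-1-one
Product: 42 2-{(1S)-1-[4,11-bis(triethylsilyloxy)-ent-eudesman-1-yl]-3-methylbutyl}-5-ethoxy-3-(triisopropylsilyloxy)phenol, via vinylketene 38 (not isolated), via vinylcyclobutenone 39 (not isolated), via dienylketene 40 (not isolated), via cyclohexadienone 41 (not isolated)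
Conditions: PhMe, 110 °C, sealed tube, 37 added in portions
Reagents that add atoms: 3-ethoxycyclobut-2-en-1-one (37), CCOC1=CC(=O)C1
Why: Heating opens 37 by 4π electrocyclic ring opening to (1-ethoxyvinyl)ketene 38, whose electrophilic central carbon is attacked by the Cα-bearing, silyloxy-polarised alkyne carbon of 36 in a regioselective [2+2] cycloaddition to 39, and a second 4π opening gives dienylketene 40. The ring is closed by thermal 6π electrocyclisation to cyclohexadienone 41, which tautomerises to phenol 42, so that C1′–C2′, C5′–C6′ and C2′–C3′ are formed in one operation. The closest known reaction type is the Danheiser benzannulation of cyclobutenones with trialkylsilyloxyalkynes; a 3-alkoxycyclobutenone is a less common partner, and its push–pull stabilisation is the reason for working at 110 °C. No stereocentre is created, and the neutral thermal conditions leave Cα, the tertiary silyl ethers and the decalin centres untouched. The only selectivity needed is regiochemical: the oxygen lone pair makes the Cα-bearing alkyne carbon the nucleophile, so Cα ends on C1′ between the new hydroxyl (C2′) and the silyloxy carbon (C6′), with the ethoxy group para (C4′).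

Step 22
Reactants: 42 phenol
Product: 43 2-{(1S)-1-[4,11-bis(triethylsilyloxy)-ent-eudesman-1-yl]-3-methylbutyl}-5-ethoxybenzene-1,3-diol
Conditions: Bu4NF (1.1 equiv), THF, −20 °C; NH4Cl (aq)
Reagents that add atoms: none
Why: Fluoride desilylation cleaves the aryl silyl ether far faster than the hindered tertiary alkyl triethylsilyl ethers at low temperature, which frees the second phenol and removes the bulky group next to C5′ before formylation.

Step 23
Reactants: 43 resorcinol
Product: 45 5-{(1S)-1-[4,11-bis(triethylsilyloxy)-ent-eudesman-1-yl]-3-methylbutyl}-2-ethoxy-4,6-dihydroxybenzene-1,3-dicarbaldehyde, via bis-iminium salt 44 (not isolated)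
Conditions: POCl3, DMF, MeCN, 0 °C → rt; then NaOAc (aq), rt
Reagents that add atoms: N,N-dimethylformamide, CN(C)C=O; water, O
Why: Vilsmeier–Haack formylation of the electron-rich 2-alkyl-5-alkoxyresorcinol should occur twice, at C3′ and C5′ (the only free positions, each ortho or para to all three oxygens), as in the diformylation of phloroglucinol, and buffered hydrolysis of 44 keeps the silyl ethers.

Step 24
Reactants: 45 ethyl ether dialdehyde
Product: 46 5-{(1S)-1-[4,11-bis(triethylsilyloxy)-ent-eudesman-1-yl]-3-methylbutyl}-2,4,6-trihydroxybenzene-1,3-dicarbaldehyde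
Conditions: NaSEt, DMF, 110 °C; NH4Cl (aq)
Reagents that add atoms: none
Why: Thiolate dealkylation of an aryl alkyl ether (SN2 at the ethyl carbon) is favoured because the C4′ oxygen, flanked by two formyl groups, leaves as a vinylogous carboxylate; the basic conditions spare the tertiary C–O bonds, which a boron or aluminium halide would ionise.

Step 25
Reactants: 46 bis-silyl ether
Product: 47 5-[(1S)-1-(4,11-dihydroxy-ent-eudesman-1-yl)-3-methylbutyl]-2,4,6-trihydroxybenzene-1,3-dicarbaldehyde (CNP0409870.3)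
Conditions: HF·pyridine, pyridine, THF, 0 °C → rt
Reagents that add atoms: none
Why: Buffered fluoride desilylation removes the two tertiary triethylsilyl ethers without dehydrating the carbinols or affecting the aldehydes.

**Compound list**
1 | (S)-(+)-carvone | CC1=CC[C@@H](CC1=O)C(C)=C | starting material
2 | (2S,5S)-dihydrocarvone | C[C@H]1CC[C@@H](CC1=O)C(C)=C | intermediate
3 | (2S,5S)-5-(2-hydroxypropan-2-yl)-2-methylcyclohexan-1-one | C[C@H]1CC[C@@H](CC1=O)C(C)(C)O | intermediate
4 | (S)-1-phenylethylamine | C[C@H](N)c1ccccc1 | starting material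
5 | methyl vinyl ketone | CC(=O)C=C | starting material
6 | N-[(S)-1-phenylethyl] imine of 3 | C[C@H]1CC[C@@H](CC1=N[C@@H](C)c2ccccc2)C(C)(C)O | intermediate
7 | N-[(S)-1-phenylethyl] imine of 8 at the ring carbonyl | CC(=O)CC[C@@]1(C)CC[C@@H](CC1=N[C@@H](C)c2ccccc2)C(C)(C)O | intermediate
8 | (2R,5S)-5-(2-hydroxypropan-2-yl)-2-methyl-2-(3-oxobutyl)cyclohexan-1-one | CC(=O)CC[C@@]1(C)CC[C@@H](CC1=O)C(C)(C)O | intermediate
9 | (4aR,7S)-7-(2-hydroxypropan-2-yl)-4a-methyl-4,4a,5,6,7,8-hexahydronaphthalen-2(3H)-one | C1CC(=O)C=C2C[C@@H](C(C)(C)O)CC[C@]12C | intermediate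
10 | (4aR,7S)-7-(2-hydroxypropan-2-yl)-4a-methyl-5,6,7,8-tetrahydronaphthalen-2(4aH)-one | C1=CC(=O)C=C2C[C@@H](C(C)(C)O)CC[C@]12C | intermediate
11 | (1,3-dioxolan-2-ylmethyl)magnesium bromide | Br[Mg]CC1OCCO1 | starting material
12 | bis(trimethylsilyl) dienol ether of 13 (C3 enol and C11 hydroxyl silylated) | C3(OCCO3)C[C@@H]1C=C(O[Si](C)(C)C)C=C2C[C@@H](C(C)(C)O[Si](C)(C)C)CC[C@]12C | intermediate
13 | (4R,4aR,7S)-4-(1,3-dioxolan-2-ylmethyl)-7-(2-hydroxypropan-2-yl)-4a-methyl-4,4a,5,6,7,8-hexahydronaphthalen-2(3H)-one | C3(OCCO3)C[C@@H]1CC(=O)C=C2C[C@@H](C(C)(C)O)CC[C@]12C | intermediate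
14 | dilithium C3–C4 enolate C11 alkoxide of the trans-fused 3-ketone | [Li+].[Li+].C3(OCCO3)C[C@@H]1CC([O-])=C[C@H]2C[C@@H](C(C)(C)[O-])CC[C@]12C | intermediate
15 | 1-(1,3-dioxolan-2-ylmethyl)-3,11-bis(triethylsilyloxy)-15-nor-ent-eudesm-3-ene | C3(OCCO3)C[C@@H]1CC(O[Si](CC)(CC)CC)=C[C@H]2C[C@@H](C(C)(C)O[Si](CC)(CC)CC)CC[C@]12C | intermediate
16 | C4 alkylborane from 15 | C3(OCCO3)C[C@@H]1C[C@@H](O[Si](CC)(CC)CC)[C@H](B)[C@H]2C[C@@H](C(C)(C)O[Si](CC)(CC)CC)CC[C@]12C | intermediate
17 | 1-(1,3-dioxolan-2-ylmethyl)-3,11-bis(triethylsilyloxy)-15-nor-ent-eudesman-4-ol | C3(OCCO3)C[C@@H]1C[C@@H](O[Si](CC)(CC)CC)[C@H](O)[C@H]2C[C@@H](C(C)(C)O[Si](CC)(CC)CC)CC[C@]12C | intermediate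
18 | 1-(1,3-dioxolan-2-ylmethyl)-3,11-bis(triethylsilyloxy)-15-nor-ent-eudesman-4-one | C3(OCCO3)C[C@@H]1C[C@@H](O[Si](CC)(CC)CC)C(=O)[C@H]2C[C@@H](C(C)(C)O[Si](CC)(CC)CC)CC[C@]12C | intermediate
19 | 1-(1,3-dioxolan-2-ylmethyl)-11-(triethylsilyloxy)-15-nor-ent-eudesman-4-one | C3(OCCO3)C[C@@H]1CCC(=O)[C@H]2C[C@@H](C(C)(C)O[Si](CC)(CC)CC)CC[C@]12C | intermediate
20 | 1-(1,3-dioxolan-2-ylmethyl)-11-(triethylsilyloxy)-ent-eudesman-4-ol | C3(OCCO3)C[C@@H]1CC[C@@](C)(O)[C@H]2C[C@@H](C(C)(C)O[Si](CC)(CC)CC)CC[C@]12C | intermediate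
21 | 2-(4,11-dihydroxy-ent-eudesman-1-yl)acetaldehyde | O=CC[C@@H]1CC[C@@](C)(O)[C@H]2C[C@@H](C(C)(C)O)CC[C@]12C | intermediate
22 | 2-(4,11-dihydroxy-ent-eudesman-1-yl)acetic acid | OC(=O)C[C@@H]1CC[C@@](C)(O)[C@H]2C[C@@H](C(C)(C)O)CC[C@]12C | intermediate
23 | triethylsilyl 2-[4,11-bis(triethylsilyloxy)-ent-eudesman-1-yl]acetate | CC[Si](CC)(CC)OC(=O)C[C@@H]1CC[C@@](C)(O[Si](CC)(CC)CC)[C@H]2C[C@@H](C(C)(C)O[Si](CC)(CC)CC)CC[C@]12C | intermediate
24 | 2-[4,11-bis(triethylsilyloxy)-ent-eudesman-1-yl]acetic acid | OC(=O)C[C@@H]1CC[C@@](C)(O[Si](CC)(CC)CC)[C@H]2C[C@@H](C(C)(C)O[Si](CC)(CC)CC)CC[C@]12C | intermediate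
25 | (S)-4-benzyl-2-oxazolidinone | O=C1N[C@@H](Cc2ccccc2)CO1 | starting material
26 | mixed anhydride of 24 with pivalic acid | CC(C)(C)C(=O)OC(=O)C[C@@H]1CC[C@@](C)(O[Si](CC)(CC)CC)[C@H]2C[C@@H](C(C)(C)O[Si](CC)(CC)CC)CC[C@]12C | intermediate
27 | (S)-4-benzyl-3-{2-[4,11-bis(triethylsilyloxy)-ent-eudesman-1-yl]acetyl}oxazolidin-2-one | O=C1OC[C@H](Cc2ccccc2)N1C(=O)C[C@@H]3CC[C@@](C)(O[Si](CC)(CC)CC)[C@H]4C[C@@H](C(C)(C)O[Si](CC)(CC)CC)CC[C@]34C | intermediate
28 | 3-bromo-2-methylpropene | CC(=C)CBr | starting material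
29 | sodium Z-enolate of 27 | [Na+].[O-]/C(N1C(=O)OC[C@@H]1Cc2ccccc2)=C\[C@@H]3CC[C@@](C)(O[Si](CC)(CC)CC)[C@H]4C[C@@H](C(C)(C)O[Si](CC)(CC)CC)CC[C@]34C | intermediate
30 | (S)-4-benzyl-3-{(2S)-2-[4,11-bis(triethylsilyloxy)-ent-eudesman-1-yl]-4-methylpent-4-enoyl}oxazolidin-2-one | O=C1OC[C@H](Cc2ccccc2)N1C(=O)[C@@H](CC(C)=C)[C@@H]3CC[C@@](C)(O[Si](CC)(CC)CC)[C@H]4C[C@@H](C(C)(C)O[Si](CC)(CC)CC)CC[C@]34C | intermediate
31 | (S)-4-benzyl-3-{(2S)-2-[4,11-bis(triethylsilyloxy)-ent-eudesman-1-yl]-4-methylpentanoyl}oxazolidin-2-one | O=C1OC[C@H](Cc2ccccc2)N1C(=O)[C@@H](CC(C)C)[C@@H]3CC[C@@](C)(O[Si](CC)(CC)CC)[C@H]4C[C@@H](C(C)(C)O[Si](CC)(CC)CC)CC[C@]34C | intermediate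
32 | (2S)-2-[4,11-bis(triethylsilyloxy)-ent-eudesman-1-yl]-4-methylpentanoic acid | OC(=O)[C@@H](CC(C)C)[C@@H]1CC[C@@](C)(O[Si](CC)(CC)CC)[C@H]2C[C@@H](C(C)(C)O[Si](CC)(CC)CC)CC[C@]12C | intermediate
33 | methyl (2S)-2-[4,11-bis(triethylsilyloxy)-ent-eudesman-1-yl]-4-methylpentanoate | COC(=O)[C@@H](CC(C)C)[C@@H]1CC[C@@](C)(O[Si](CC)(CC)CC)[C@H]2C[C@@H](C(C)(C)O[Si](CC)(CC)CC)CC[C@]12C | intermediate
34 | lithium enolate of the dibromomethyl ketone from 33 | [Li+].[O-]C(=C(Br)Br)[C@@H](CC(C)C)[C@@H]1CC[C@@](C)(O[Si](CC)(CC)CC)[C@H]2C[C@@H](C(C)(C)O[Si](CC)(CC)CC)CC[C@]12C | intermediate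
35 | lithium ynolate | [Li+].[O-]C#C[C@@H](CC(C)C)[C@@H]1CC[C@@](C)(O[Si](CC)(CC)CC)[C@H]2C[C@@H](C(C)(C)O[Si](CC)(CC)CC)CC[C@]12C | intermediate
36 | ynol silyl ether: triisopropyl{[(3S)-3-[4,11-bis(triethylsilyloxy)-ent-eudesman-1-yl]-5-methylhex-1-yn-1-yl]oxy}silane | CC(C)C[C@H](C#CO[Si](C(C)C)(C(C)C)C(C)C)[C@@H]1CC[C@@](C)(O[Si](CC)(CC)CC)[C@H]2C[C@@H](C(C)(C)O[Si](CC)(CC)CC)CC[C@]12C | intermediate
37 | 3-ethoxycyclobut-2-en-1-one | CCOC1=CC(=O)C1 | starting material
38 | (1-ethoxyvinyl)ketene (3-ethoxybuta-1,3-dien-1-one) | C=C(OCC)C=C=O | intermediate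
39 | 2-(Cα substituent)-3-(triisopropylsilyloxy)-4-(1-ethoxyvinyl)cyclobut-2-en-1-one (ring CH configuration not defined) | O=C1C(=C(O[Si](C(C)C)(C(C)C)C(C)C)C1C(OCC)=C)[C@@H](CC(C)C)[C@@H]3CC[C@@](C)(O[Si](CC)(CC)CC)[C@H]4C[C@@H](C(C)(C)O[Si](CC)(CC)CC)CC[C@]34C | intermediate
40 | dienylketene from 39 | O=C=C(/C(O[Si](C(C)C)(C(C)C)C(C)C)=C\C(OCC)=C)[C@@H](CC(C)C)[C@@H]3CC[C@@](C)(O[Si](CC)(CC)CC)[C@H]4C[C@@H](C(C)(C)O[Si](CC)(CC)CC)CC[C@]34C | intermediate
41 | 5-ethoxy-3-(triisopropylsilyloxy)-2-(Cα substituent)cyclohexa-2,4-dien-1-one | O=C1CC(OCC)=CC(O[Si](C(C)C)(C(C)C)C(C)C)=C1[C@@H](CC(C)C)[C@@H]3CC[C@@](C)(O[Si](CC)(CC)CC)[C@H]4C[C@@H](C(C)(C)O[Si](CC)(CC)CC)CC[C@]34C | intermediate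
42 | 2-{(1S)-1-[4,11-bis(triethylsilyloxy)-ent-eudesman-1-yl]-3-methylbutyl}-5-ethoxy-3-(triisopropylsilyloxy)phenol | CC(C)C[C@H](c1c(O)cc(OCC)cc1O[Si](C(C)C)(C(C)C)C(C)C)[C@@H]1CC[C@@](C)(O[Si](CC)(CC)CC)[C@H]2C[C@@H](C(C)(C)O[Si](CC)(CC)CC)CC[C@]12C | intermediate
43 | 2-{(1S)-1-[4,11-bis(triethylsilyloxy)-ent-eudesman-1-yl]-3-methylbutyl}-5-ethoxybenzene-1,3-diol | CC(C)C[C@H](c1c(O)cc(OCC)cc1O)[C@@H]1CC[C@@](C)(O[Si](CC)(CC)CC)[C@H]2C[C@@H](C(C)(C)O[Si](CC)(CC)CC)CC[C@]12C | intermediate
44 | C3′,C5′-bis(dimethyliminiomethyl) dichloride of 43 | CC(C)C[C@H](c1c(O)c(C=[N+](C)C)c(OCC)c(C=[N+](C)C)c1O)[C@@H]1CC[C@@](C)(O[Si](CC)(CC)CC)[C@H]2C[C@@H](C(C)(C)O[Si](CC)(CC)CC)CC[C@]12C.[Cl-].[Cl-] | intermediate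
45 | 5-{(1S)-1-[4,11-bis(triethylsilyloxy)-ent-eudesman-1-yl]-3-methylbutyl}-2-ethoxy-4,6-dihydroxybenzene-1,3-dicarbaldehyde | CC(C)C[C@H](c1c(O)c(C=O)c(OCC)c(C=O)c1O)[C@@H]1CC[C@@](C)(O[Si](CC)(CC)CC)[C@H]2C[C@@H](C(C)(C)O[Si](CC)(CC)CC)CC[C@]12C | intermediate
46 | 5-{(1S)-1-[4,11-bis(triethylsilyloxy)-ent-eudesman-1-yl]-3-methylbutyl}-2,4,6-trihydroxybenzene-1,3-dicarbaldehyde | CC(C)C[C@H](c1c(O)c(C=O)c(O)c(C=O)c1O)[C@@H]1CC[C@@](C)(O[Si](CC)(CC)CC)[C@H]2C[C@@H](C(C)(C)O[Si](CC)(CC)CC)CC[C@]12C | intermediate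
47 | CNP0409870.3 | CC(C)C[C@H](c1c(O)c(C=O)c(O)c(C=O)c1O)[C@@H]1CC[C@@](C)(O)[C@H]2C[C@@H](C(C)(C)O)CC[C@]12C | target

**Step count and risks**
Total step count: 25. Longest linear sequence: 25 steps (1 → 47); 4, 5, 11, 25, 28 and 37 are purchased.

Steps most likely to fail:

Step 21 (key step). The 4π opening of the donor-stabilised cyclobutenone may be slower than thermal silyl migration in the ynol ether, and the product phenol may be acylated by the ketene. The fallback sets out from 36 and makes the same ketene 38 at room temperature by 1,4-dehydrochlorination. Commercial ethyl (E)-3-ethoxybut-2-enoate is saponified (LiOH, THF/H2O) to (E)-3-ethoxybut-2-enoic acid F1, which oxalyl chloride (cat. DMF, CH2Cl2) converts into (E)-3-ethoxybut-2-enoyl chloride F2. F2 is added slowly with Et3N to 36 in PhMe at rt, so that 38 is captured by [2+2] cycloaddition as 39. Warming to 80 °C then carries 39 through 40 and 41, and the route is rejoined at 42.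

Step 20. The hindered α-branched ester may be enolised by the lithium amide or the carbenoid instead of undergoing carbonyl addition, with loss of material and of Cα integrity. The fallback sets out from 33 and reaches the ynolate by acetylide oxidation instead of carbenoid rearrangement. Reduction with i-Bu2AlH (CH2Cl2, −78 °C) gives (2S)-2-[4,11-bis(triethylsilyloxy)-ent-eudesman-1-yl]-4-methylpentanal F3. Corey–Fuchs olefination (CBr4, PPh3, Et3N, CH2Cl2, 0 °C) gives the 1,1-dibromoalkene F4, and n-BuLi (2 equiv, THF, −78 °C) converts it into the lithium acetylide F5. Oxidation in the same flask with lithium tert-butyl peroxide (t-BuOOH, LiN(SiMe3)2) gives ynolate 35, and silylation with i-Pr3SiCl rejoins the route at 36.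

Step 6. The internally chelated acetal Grignard reagent may react too slowly at the neopentyl β-carbon C1, or 1,2-addition may compete. The fallback sets out from 10 and uses the much more reactive allyl copper reagent (allylmagnesium bromide, CuBr·SMe2, Me3SiCl, THF, −78 °C), which should add at C1 with the same facial preference to give the bis-silyl allyl dienol ether F6. Methanolysis (K2CO3, MeOH) gives the 1-allyl enone F7. Ozonolysis of the isolated terminal alkene, which is far more electron-rich than the enone double bond (O3, CH2Cl2/MeOH, −78 °C, stopped at first excess; PPh3), gives the enone aldehyde F8. Chemoselective acetalisation of the aldehyde (ethylene glycol, pyridinium tosylate, benzene, rt) rejoins the route at 13.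

Further compounds
F1 | step 21 | (E)-3-ethoxybut-2-enoic acid | CCO/C(C)=C/C(=O)O
F2 | step 21 | (E)-3-ethoxybut-2-enoyl chloride | CCO/C(C)=C/C(=O)Cl
F3 | step 20 | (2S)-2-[4,11-bis(triethylsilyloxy)-ent-eudesman-1-yl]-4-methylpentanal | O=C[C@@H](CC(C)C)[C@@H]1CC[C@@](C)(O[Si](CC)(CC)CC)[C@H]2C[C@@H](C(C)(C)O[Si](CC)(CC)CC)CC[C@]12C
F4 | step 20 | (3S)-1,1-dibromo-3-[4,11-bis(triethylsilyloxy)-ent-eudesman-1-yl]-5-methylhex-1-ene | BrC(Br)=C[C@@H](CC(C)C)[C@@H]1CC[C@@](C)(O[Si](CC)(CC)CC)[C@H]2C[C@@H](C(C)(C)O[Si](CC)(CC)CC)CC[C@]12C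
F5 | step 20 | lithium acetylide of (3S)-3-[4,11-bis(triethylsilyloxy)-ent-eudesman-1-yl]-5-methylhex-1-yne | [Li]C#C[C@@H](CC(C)C)[C@@H]1CC[C@@](C)(O[Si](CC)(CC)CC)[C@H]2C[C@@H](C(C)(C)O[Si](CC)(CC)CC)CC[C@]12C
F6 | step 6 | bis(trimethylsilyl) dienol ether of the 1-allyl enone | C=CC[C@@H]1C=C(O[Si](C)(C)C)C=C2C[C@@H](C(C)(C)O[Si](C)(C)C)CC[C@]12C
F7 | step 6 | (4R,4aR,7S)-4-allyl-7-(2-hydroxypropan-2-yl)-4a-methyl-4,4a,5,6,7,8-hexahydronaphthalen-2(3H)-one | C=CC[C@@H]1CC(=O)C=C2C[C@@H](C(C)(C)O)CC[C@]12C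
F8 | step 6 | 2-[(1R,8aR,6S)-6-(2-hydroxypropan-2-yl)-8a-methyl-3-oxo-1,2,3,5,6,7,8,8a-octahydronaphthalen-1-yl]acetaldehyde | O=CC[C@@H]1CC(=O)C=C2C[C@@H](C(C)(C)O)CC[C@]12C
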